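Ring A, the terminal 2,4,6-trihydroxyphenoxy ring, is not coupled to ring B but grown around its crowded C-1–O bond. Its C-6/C-1/C-2 segment is an aryloxymalonyl unit and C-3/C-4/C-5 an acetonedicarboxylate, so one magnesium-mediated [3+3] double C-acylation forges C-2–C-3 and C-5–C-6, closes the carbocycle and aromatises it. The precursor is the ring-B aryloxymalonate (4-OBn, 3,5-OMe), made by SN2 at the malonate carbon. Since two methyl esters beside an acidic C–H are weak acyl donors, one is turned into the acid chloride. Rings C–F follow by copper C–O couplings that always pair a hindered phenol with an open or formyl-activated bromide; BBr3 finishes.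

Key step: step 5

Remark (numbering): rings are lettered A–F from the 2,4,6-trihydroxyphenoxy end. In rings B, D and E, C-1 carries the oxygen to the preceding ring and C-4 (between two OH) the oxygen to the next ring. Ring C is C-1 (O to B), C-2 (O to D), C-3 to C-5 (OH), C-6 (H). Ring F is bound through C-1.
Remark (stereochemistry): the target has no stereocentre and its diaryl ether axes rotate freely, so it is achiral and no enantiomer has to be selected. The labile stereocentres of 7, 9 and 10 are carried as mixtures and vanish on aromatisation.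

Step 1
Reactants: 1 syringaldehyde (4-hydroxy-3,5-dimethoxybenzaldehyde)
Product: 2 4-(benzyloxy)-3,5-dimethoxybenzaldehyde
Conditions: BnBr, K2CO3, DMF, 60 °C
Reagents that add atoms: benzyl bromide, BrCc1ccccc1
Why: Williamson ether synthesis on an acidic para-formyl phenol, which should mask the future ring B C-4 oxygen with the only group of the route that hydrogenolysis can lift.

Step 2
Reactants: 2 4-(benzyloxy)-3,5-dimethoxybenzaldehyde
Product: 4 4-(benzyloxy)-3,5-dimethoxyphenol, via aryl formate 3 (not isolated)
Conditions: mCPBA, CH2Cl2, 0 °C to rt; aq. NaHCO3 wash; then K2CO3 (cat.), MeOH, rt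
Reagents that add atoms: mCPBA, OOC(=O)c1cccc(Cl)c1
Why: Baeyer–Villiger oxidation, preferred to alkaline peroxide because the aldehyde has no free ortho or para hydroxyl; the para-alkoxyaryl group should migrate rather than hydride, and the formate is removed by transesterification.

Step 3
Reactants: 4 4-(benzyloxy)-3,5-dimethoxyphenol; 5 dimethyl chloromalonate
Product: 6 dimethyl 2-[4-(benzyloxy)-3,5-dimethoxyphenoxy]malonate
Conditions: K2CO3, acetone, reflux
Reagents that add atoms: none
Why: SN2 O-alkylation of an unhindered phenoxide at the sp3 malonate carbon, a standard entry to aryloxymalonates, which lays down the later crowded ring A C-1–O bond without steric penalty.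

Step 4
Reactants: 6 dimethyl 2-[4-(benzyloxy)-3,5-dimethoxyphenoxy]malonate
Product: 7 2-[4-(benzyloxy)-3,5-dimethoxyphenoxy]-3-methoxy-3-oxopropanoic acid (malonic half-ester, racemic)
Conditions: KOH (1.0 equiv), MeOH–THF, 0 °C to rt; cold 1 M HCl
Reagents that add atoms: potassium hydroxide, [K+].[OH-]
Why: Selective monosaponification of a symmetric malonate, self-limiting because the first carboxylate shields the second ester from hydroxide; it opens the way to one strongly activated acyl group, and the half-acid is kept cold to avoid decarboxylation.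

Step 5
Reactants: 7 malonic half-ester; 8 dimethyl 1,3-acetonedicarboxylate
Product: 11 dimethyl 2,4,6-trihydroxy-5-[4-(benzyloxy)-3,5-dimethoxyphenoxy]isophthalate (rings A–B), via half-ester acid chloride 9 (not isolated), via open-chain dioxo triester 10 (not isolated)
Conditions: (COCl)2, DMF (cat.), CH2Cl2, 0 °C to rt, evaporate; add to 8 (1.2 equiv), MgCl2, pyridine, CH2Cl2, 0 °C to rt; then Mg(OMe)2, MeOH, 60 °C; 1 M HCl
Reagents that add atoms: none
Why: Proposed new method: the magnesium chelate of 8 is acylated at carbon by chloride 9 (directly or through the derived aryloxy(methoxycarbonyl)ketene), which sets C-2–C-3 and leaves 10 as a chelated tricarbonyl enolate, and magnesium methoxide then enolises the remaining methylene C-5, which attacks the pendant methyl ester carbon C-6 and expels methoxide. The closest known reaction types are the MgCl2/amine C-acylation of acetonedicarboxylates and other β-keto esters with acid chlorides, the alkoxide-induced Claisen cyclisation of 3,5-dioxo diesters and of 2-pyranones to phloroglucinols, and the sodium-mediated condensation of simple malonates with acetonedicarboxylates, none of which has been run with a 2-aryloxymalonyl donor. The single ring closes in a Dieckmann-type 6-(enolexo)-exo-trig mode and the cyclohexane-1,3,5-trione so formed tautomerises three times to the benzene ring. No stereocentre is created and the labile ones of 7, 9 and 10 disappear. The step needs C- over O-acylation: chelation ties up the enolate oxygens, and any pyranone or the non-aromatisable product of attack by C-1 on the distal ester is reopened by methoxide, whereas the salicylate-type magnesium phenoxide of 11 is an irreversible sink. Regiochemistry is not at stake because 8 is symmetric and either malonyl carbonyl leads to the same symmetric product, and the slight excess of 8 should suppress double acylation.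

Step 6
Reactants: 11 dimethyl 2,4,6-trihydroxy-5-[4-(benzyloxy)-3,5-dimethoxyphenoxy]isophthalate
Product: 13 2-[4-(benzyloxy)-3,5-dimethoxyphenoxy]benzene-1,3,5-triol, via isophthalic diacid 12 (not isolated)
Conditions: 3 M aq. KOH (degassed), reflux, Ar; then HCl to pH 2, 60 °C
Reagents that add atoms: none
Why: Ester saponification followed by decarboxylation of a phloroglucinol dicarboxylic acid, which loses CO2 through its β-keto acid tautomers on gentle warming, while benzyl, methyl and diaryl ethers are inert to aqueous alkali and exclusion of air protects the triol.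

Step 7
Reactants: 13 2-[4-(benzyloxy)-3,5-dimethoxyphenoxy]benzene-1,3,5-triol
Product: 14 2-[4-(benzyloxy)-3,5-dimethoxyphenoxy]-1,3,5-trimethoxybenzene
Conditions: Me2SO4, K2CO3, acetone, reflux
Reagents that add atoms: dimethyl sulfate, COS(=O)(=O)OC
Why: Williamson O-methylation under the weak-base/acetone conditions that are standard for phloroglucinols and favour O- over C-alkylation.

Step 8
Reactants: 14 2-[4-(benzyloxy)-3,5-dimethoxyphenoxy]-1,3,5-trimethoxybenzene
Product: 15 2,6-dimethoxy-4-(2,4,6-trimethoxyphenoxy)phenol (A–B phenol)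
Conditions: H2 (1 atm), 10% Pd/C, EtOAc–MeOH, rt
Reagents that add atoms: none
Why: Catalytic hydrogenolysis of the single benzyl aryl ether, which should free the ring B C-4 hydroxyl and leave methyl and diaryl ethers untouched.

Step 9
Reactants: 16 5-bromo-1,2,3-trimethoxybenzene
Product: 17 6-bromo-2,3,4-trimethoxybenzaldehyde (ring C block)
Conditions: Cl2CHOMe, TiCl4, CH2Cl2, −10 to 0 °C; ice/dil. HCl
Reagents that add atoms: dichloromethyl methyl ether, COC(Cl)Cl; water, O
Why: Rieche formylation (Friedel–Crafts type); the two open positions of 16 are equivalent and each lies ortho and para to methoxy groups, so only one aldehyde can form, with bromine at ring C C-1 next to the formyl carbon on C-2.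

Step 10
Reactants: 15 A–B phenol; 17 6-bromo-2,3,4-trimethoxybenzaldehyde
Product: 18 6-[2,6-dimethoxy-4-(2,4,6-trimethoxyphenoxy)phenoxy]-2,3,4-trimethoxybenzaldehyde (rings A–B–C)
Conditions: CuI (20 mol %), N,N-dimethylglycine·HCl (40 mol %), Cs2CO3, dioxane, 100 °C, Ar
Reagents that add atoms: none
Why: Ligand-accelerated Ullmann diaryl ether synthesis, in which the ortho-formyl group lowers the electron density at C–Br and can guide copper, so that the tri-ortho-substituted B–O–C ether is made on an activated bromide whose other ortho position is free.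

Step 11
Reactants: 18 A–B–C aldehyde
Product: 20 6-[2,6-dimethoxy-4-(2,4,6-trimethoxyphenoxy)phenoxy]-2,3,4-trimethoxyphenol (A–B–C phenol), via aryl formate 19 (not isolated)
Conditions: mCPBA (1.1 equiv), NaHCO3, CH2Cl2, 0 °C; then K2CO3 (cat.), MeOH, rt
Reagents that add atoms: mCPBA, OOC(=O)c1cccc(Cl)c1
Why: Baeyer–Villiger oxidation in which the migrating ring C carbon has two ortho and one para oxygen donors, so that formate formation should outpace peracid attack on the electron-rich rings, and methanolysis turns the activating formyl group into the ring C C-2 hydroxyl.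

Step 12
Reactants: 21 3,4,5-trimethoxyphenylboronic acid; 22 4-bromo-2,6-dimethoxyphenol
Product: 23 5-(4-bromo-2,6-dimethoxyphenoxy)-1,2,3-trimethoxybenzene (rings F–E)
Conditions: Cu(OAc)2, pyridine, 4 Å MS, CH2Cl2, dry air, rt
Reagents that add atoms: none
Why: Chan–Lam coupling, which tolerates di-ortho-substituted phenols when the boronic acid is unhindered and leaves the aryl bromide untouched at room temperature, while the bromine blocks para oxidative dimerisation of the phenol.

Step 13
Reactants: 23 5-(4-bromo-2,6-dimethoxyphenoxy)-1,2,3-trimethoxybenzene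
Product: 26 [3,5-dimethoxy-4-(3,4,5-trimethoxyphenoxy)phenyl]boronic acid, via aryllithium 24 (not isolated), via lithium aryltriisopropoxyborate 25 (not isolated)
Conditions: B(OiPr)3, then n-BuLi, THF–toluene, −78 °C; 1 M HCl, rt
Reagents that add atoms: triisopropyl borate, CC(C)OB(OC(C)C)OC(C)C; water, O
Why: Bromine–lithium exchange with in-situ borate quench, in which exchange is faster than ortho-lithiation or attack of butyllithium on the borate, so the aryllithium should be trapped before it can isomerise.

Step 14
Reactants: 26 F–E boronic acid; 22 4-bromo-2,6-dimethoxyphenol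
Product: 27 5-[4-(4-bromo-2,6-dimethoxyphenoxy)-2,6-dimethoxyphenoxy]-1,2,3-trimethoxybenzene (rings F–E–D)
Conditions: Cu(OAc)2, pyridine, 4 Å MS, CH2Cl2, dry air, rt
Reagents that add atoms: none
Why: Second Chan–Lam coupling with the same logic as step 12, the boron sitting on the open E C-1 and the oxygen on the crowded D C-4.

Step 15
Reactants: 20 A–B–C phenol; 27 F–E–D bromide
Product: 28 pentadeca-O-methyl ether of the target (rings A–F)
Conditions: CuI (20 mol %), picolinic acid (40 mol %), K3PO4, DMSO, 100 °C, Ar
Reagents that add atoms: none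
Why: Ullmann-type diaryl ether synthesis with the copper/picolinic acid system developed for hindered phenols, in which all crowding lies on the phenoxide (ring C C-2) and the bromide carbon D C-1 has two free ortho positions.

Step 16
Reactants: 28 pentadeca-O-methyl ether
Product: 29 target CNP0270681.0
Conditions: BBr3 (excess), CH2Cl2, −78 °C to rt, Ar; ice-water
Reagents that add atoms: none
Why: Lewis-acid cleavage of aryl methyl ethers, in which boron binds each methoxy oxygen and bromide attacks the methyl carbon by SN2, so that the five diaryl ether bonds, which offer only sp2 carbons, should stay intact.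

Compound list
1 | syringaldehyde | COc1cc(C=O)cc(OC)c1O | starting material
2 | 4-(benzyloxy)-3,5-dimethoxybenzaldehyde | COc1cc(C=O)cc(OC)c1OCc1ccccc1 | intermediate
3 | 4-(benzyloxy)-3,5-dimethoxyphenyl formate | COc1cc(OC=O)cc(OC)c1OCc1ccccc1 | intermediate
4 | 4-(benzyloxy)-3,5-dimethoxyphenol | COc1cc(O)cc(OC)c1OCc1ccccc1 | intermediate
5 | dimethyl chloromalonate | COC(=O)C(Cl)C(=O)OC | starting material
6 | dimethyl 2-[4-(benzyloxy)-3,5-dimethoxyphenoxy]malonate | COC(=O)C(Oc1cc(OC)c(OCc2ccccc2)c(OC)c1)C(=O)OC | intermediate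
7 | 2-[4-(benzyloxy)-3,5-dimethoxyphenoxy]-3-methoxy-3-oxopropanoic acid (racemic) | COC(=O)C(Oc1cc(OC)c(OCc2ccccc2)c(OC)c1)C(=O)O | intermediate
8 | dimethyl 1,3-acetonedicarboxylate | COC(=O)CC(=O)CC(=O)OC | starting material
9 | methyl 2-[4-(benzyloxy)-3,5-dimethoxyphenoxy]-3-chloro-3-oxopropanoate (racemic) | COC(=O)C(Oc1cc(OC)c(OCc2ccccc2)c(OC)c1)C(=O)Cl | intermediate
10 | dimethyl 2-[4-(benzyloxy)-3,5-dimethoxyphenoxy]-4-(methoxycarbonyl)-3,5-dioxoheptanedioate (keto form of the magnesium chelate, stereoisomer mixture) | COC(=O)C(Oc1cc(OC)c(OCc2ccccc2)c(OC)c1)C(=O)C(C(=O)OC)C(=O)CC(=O)OC | intermediate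
11 | dimethyl 2,4,6-trihydroxy-5-[4-(benzyloxy)-3,5-dimethoxyphenoxy]isophthalate | COC(=O)c1c(O)c(C(=O)OC)c(O)c(Oc2cc(OC)c(OCc3ccccc3)c(OC)c2)c1O | intermediate
12 | 2,4,6-trihydroxy-5-[4-(benzyloxy)-3,5-dimethoxyphenoxy]isophthalic acid | OC(=O)c1c(O)c(C(=O)O)c(O)c(Oc2cc(OC)c(OCc3ccccc3)c(OC)c2)c1O | intermediate
13 | 2-[4-(benzyloxy)-3,5-dimethoxyphenoxy]benzene-1,3,5-triol | Oc1cc(O)c(Oc2cc(OC)c(OCc3ccccc3)c(OC)c2)c(O)c1 | intermediate
14 | 2-[4-(benzyloxy)-3,5-dimethoxyphenoxy]-1,3,5-trimethoxybenzene | COc1cc(OC)c(Oc2cc(OC)c(OCc3ccccc3)c(OC)c2)c(OC)c1 | intermediate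
15 | 2,6-dimethoxy-4-(2,4,6-trimethoxyphenoxy)phenol | COc1cc(OC)c(Oc2cc(OC)c(O)c(OC)c2)c(OC)c1 | intermediate
16 | 5-bromo-1,2,3-trimethoxybenzene | COc1cc(Br)cc(OC)c1OC | starting material
17 | 6-bromo-2,3,4-trimethoxybenzaldehyde | O=Cc1c(Br)cc(OC)c(OC)c1OC | intermediate
18 | 6-[2,6-dimethoxy-4-(2,4,6-trimethoxyphenoxy)phenoxy]-2,3,4-trimethoxybenzaldehyde | O=Cc1c(Oc2c(OC)cc(Oc3c(OC)cc(OC)cc3OC)cc2OC)cc(OC)c(OC)c1OC | intermediate
19 | 6-[2,6-dimethoxy-4-(2,4,6-trimethoxyphenoxy)phenoxy]-2,3,4-trimethoxyphenyl formate | O=COc1c(Oc2c(OC)cc(Oc3c(OC)cc(OC)cc3OC)cc2OC)cc(OC)c(OC)c1OC | intermediate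
20 | 6-[2,6-dimethoxy-4-(2,4,6-trimethoxyphenoxy)phenoxy]-2,3,4-trimethoxyphenol | Oc1c(Oc2c(OC)cc(Oc3c(OC)cc(OC)cc3OC)cc2OC)cc(OC)c(OC)c1OC | intermediate
21 | 3,4,5-trimethoxyphenylboronic acid | COc1cc(B(O)O)cc(OC)c1OC | starting material
22 | 4-bromo-2,6-dimethoxyphenol | COc1cc(Br)cc(OC)c1O | starting material
23 | 5-(4-bromo-2,6-dimethoxyphenoxy)-1,2,3-trimethoxybenzene | COc1cc(Oc2c(OC)cc(Br)cc2OC)cc(OC)c1OC | intermediate
24 | [3,5-dimethoxy-4-(3,4,5-trimethoxyphenoxy)phenyl]lithium | [Li]c1cc(OC)c(Oc2cc(OC)c(OC)c(OC)c2)c(OC)c1 | intermediate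
25 | lithium [3,5-dimethoxy-4-(3,4,5-trimethoxyphenoxy)phenyl]triisopropoxyborate | [Li+].CC(C)O[B-](OC(C)C)(OC(C)C)c1cc(OC)c(Oc2cc(OC)c(OC)c(OC)c2)c(OC)c1 | intermediate
26 | [3,5-dimethoxy-4-(3,4,5-trimethoxyphenoxy)phenyl]boronic acid | OB(O)c1cc(OC)c(Oc2cc(OC)c(OC)c(OC)c2)c(OC)c1 | intermediate
27 | 5-[4-(4-bromo-2,6-dimethoxyphenoxy)-2,6-dimethoxyphenoxy]-1,2,3-trimethoxybenzene | COc1cc(Oc2c(OC)cc(Oc3c(OC)cc(Br)cc3OC)cc2OC)cc(OC)c1OC | intermediate
28 | pentadeca-O-methyl ether of the target | COc1cc(OC)c(Oc2cc(OC)c(Oc3cc(OC)c(OC)c(OC)c3Oc3cc(OC)c(Oc4cc(OC)c(Oc5cc(OC)c(OC)c(OC)c5)c(OC)c4)c(OC)c3)c(OC)c2)c(OC)c1 | intermediate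
29 | CNP0270681.0 (achiral) | Oc1cc(O)c(Oc2cc(O)c(Oc3cc(O)c(O)c(O)c3Oc3cc(O)c(Oc4cc(O)c(Oc5cc(O)c(O)c(O)c5)c(O)c4)c(O)c3)c(O)c2)c(O)c1 | target

Total step count: 16. Longest linear sequence: 12 steps (1–8, 10, 11, 15, 16).

Steps most likely to fail

1. Step 5.
- What may go wrong: kinetic O-acylation and lactonisation that does not revert; methoxide-induced retro-Claisen cleavage of the open-chain triester; ketene dimerisation; intramolecular Friedel–Crafts acylation of the activated ring B by the acid chloride; or self-condensation of 8 outrunning the cross-acylation.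
- Fallback (known chemistry, ring A bought instead of built): it sets out from 22, which is benzylated (BnBr, K2CO3, DMF) to 2-(benzyloxy)-5-bromo-1,3-dimethoxybenzene F1. An Ullmann-type coupling of F1 with commercial 2,4,6-trimethoxyphenol (CuI, picolinic acid, K3PO4, DMSO, 100 °C) again pairs a hindered phenol with an open bromide. It should give 14, where the route is rejoined before step 8.

2. Step 15.
- What may go wrong: slow C–O bond formation at the doubly flanked phenoxide, so that protodebromination of the bromide and oxidative degradation of the electron-rich phenoxide at 100 °C take over.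
- Fallback (oxidative copper(II) coupling at room temperature instead of a hot copper(I)/halide coupling): it sets out from 27. Bromine–lithium exchange in the presence of triisopropyl borate, as in step 13, passes through the F–E–D aryllithium F2 and the lithium F–E–D-aryltriisopropoxyborate F3. Acid hydrolysis then gives the F–E–D boronic acid F4. A Chan–Lam coupling of F4 with 20 (Cu(OAc)2, pyridine, 4 Å MS, CH2Cl2, dry air, rt) should return to the route at 28.

3. Step 16.
- What may go wrong: incomplete ether cleavage, because partly demethylated borates precipitate from dichloromethane, and air oxidation of the pyrogallol rings during isolation of the free polyphenol.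
- Fallback (derivatise, purify, release): it sets out from 28. The crude product of the BBr3 treatment is acetylated at once (Ac2O, pyridine, rt) to the pentadecaacetate of the target F5. F5 is stable and can be separated on silica from under-cleaved material, which is resubmitted. Acid-catalysed methanolysis under argon (AcCl cat., MeOH, rt) then releases 29.

Further compounds
F1 | step 5 | 2-(benzyloxy)-5-bromo-1,3-dimethoxybenzene | COc1cc(Br)cc(OC)c1OCc1ccccc1
F2 | step 15 | {4-[3,5-dimethoxy-4-(3,4,5-trimethoxyphenoxy)phenoxy]-3,5-dimethoxyphenyl}lithium | [Li]c1cc(OC)c(Oc2cc(OC)c(Oc3cc(OC)c(OC)c(OC)c3)c(OC)c2)c(OC)c1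
F3 | step 15 | lithium {4-[3,5-dimethoxy-4-(3,4,5-trimethoxyphenoxy)phenoxy]-3,5-dimethoxyphenyl}triisopropoxyborate | [Li+].CC(C)O[B-](OC(C)C)(OC(C)C)c1cc(OC)c(Oc2cc(OC)c(Oc3cc(OC)c(OC)c(OC)c3)c(OC)c2)c(OC)c1
F4 | step 15 | {4-[3,5-dimethoxy-4-(3,4,5-trimethoxyphenoxy)phenoxy]-3,5-dimethoxyphenyl}boronic acid | OB(O)c1cc(OC)c(Oc2cc(OC)c(Oc3cc(OC)c(OC)c(OC)c3)c(OC)c2)c(OC)c1
F5 | step 16 | pentadecaacetate of the target | CC(=O)Oc1cc(OC(C)=O)c(Oc2cc(OC(C)=O)c(Oc3cc(OC(C)=O)c(OC(C)=O)c(OC(C)=O)c3Oc3cc(OC(C)=O)c(Oc4cc(OC(C)=O)c(Oc5cc(OC(C)=O)c(OC(C)=O)c(OC(C)=O)c5)c(OC(C)=O)c4)c(OC(C)=O)c3)c(OC(C)=O)c2)c(OC(C)=O)c1
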